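The constants were drawn at random within sensible limits; the flask was simulated.

I decided to follow the reagent first and come to the target afterwards, in these two flasks, which differ in their time.

| flask | starting material | reagent | time |
|---|---|---|---|
| south | 0.050 M | 0.0500 M | 3.0 h |
| east | 0.050 M | 0.0500 M | 10 h |

    reagent ⇌ dormant form (K1 = 26, k1 = 0.33 h⁻¹)
    starting material + reagent → intermediate + released group (k2 = 9.9 L mol⁻¹ h⁻¹)
    starting material → decomposition product (k3 = 5.0 × 10⁻⁴ h⁻¹)
    intermediate ⇌ isomer of the product (K4 = 2.5, k4 = 0.048 h⁻¹)
    intermediate ⇌ target (K5 = 2.5, k5 = 1.8 h⁻¹)
    intermediate → side product (k6 = 0.43 h⁻¹)

- which of the two there is more of at the end, south (target / side product)
- which of the two there is more of at the end, east (target / side product)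
- how much target is there at the end, in percent of the starting material charged: south
- how much target is there at the end, in percent of the starting material charged: east

The dormant form returns at 0.0127 h⁻¹, much slower than the reagent leaves at 0.33 h⁻¹, so I dropped the return. Dividing reagent loss by starting-material loss then folded the givens into one competition number, the coupling constant times the charge of starting material over the constant for going dormant, 1.50, which says that at the start the reagent couples that many times as fast as it goes dormant. Integrated, the balance reads: reagent left, in charges of starting material, equals reagent charged, less the fraction of starting material used, less minus-ln(fraction left) over that number. At equal charges, with the return left out, it reaches zero with 48.4% left, so in this one-way reckoning the reagent is the limiting reagent and 51.6% couples, which I took as an estimate and not as a ceiling on the real flask.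

That number says how much, not when, so it was not enough. The relaxation half-life of intermediate and target, 0.275 h, is short against 3.0 h, so I treated them as one pool, 71.4% of it target, draining to side product at 0.123 h⁻¹. I fed it exponentially at the starting reagent loss rate, 0.825 h⁻¹, which overstates the later feed. This gave target 26.3% against side product 10.4% in south, and 12.7% against 33.9% in east.

The forecast named target for south and side product for east, with target at 23% and 13%, holding that “That target pool then drains through the intermediate to side product at about 0.12 per hour”.

The simulation gave target in south, 22.3% against 13.0%, and side product in east, 32.6% against 12.9% of target, so my south target stood high. With south's 54% of starting material left, the balance gives reagent at 12.9% of its charge, and the flask held 14%. A neighbour of south with 0.020 M of starting material, 2.50 equiv of reagent, has the number 0.600; from its 45.1% left, the balance gives reagent at 25.0% of its charge, the flask held 26.3%, and its target stood at 26.6%.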